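Time does little to the uncatalysed product: in the ash run it reads 44.3% at 0.500 min and 43.9% at 3.00 min. So it is a burst, and its size is what counts.

in all of them: substrate 0.050 M

|  | reagent | catalyst | remark | time |
|---|---|---|---|---|
| oak | 1.2 equiv | 0.31 mol% | run made earlier |  |
| ash | 5 equiv | 0.31 mol% | run made earlier |  |
| cedar | 2.5 equiv | 0.62 mol% | run made earlier |  |
| flask | 2.50 equiv | 0.31 mol% |  | 3.0 min |

| run | time / min | target / % | uncatalysed product / % |
|---|---|---|---|
| oak | 0.500 | 19.4 | 14.0 |
| oak | 1.00 | 37.4 | 13.5 |
| oak | 1.50 | 49.6 | 17.2 |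
| oak | 2.00 | 56.8 | 15.1 |
| oak | 2.50 | 59.5 | 13.9 |
| oak | 3.00 | 65.7 | 14.0 |
| ash | 0.500 | 40.2 | 44.3 |
| ash | 1.00 | 51.7 | 43.6 |
| ash | 1.50 | 57.3 | 44.4 |
| ash | 2.00 | 56.9 | 44.2 |
| ash | 2.50 | 55.6 | 44.5 |
| ash | 3.00 | 55.8 | 43.9 |
| cedar | 0.250 | 34.1 | 15.5 |
| cedar | 0.417 | 53.5 | 13.9 |
| cedar | 0.833 | 73.9 | 15.4 |
| cedar | 1.50 | 82.3 | 15.7 |
| cedar | 3.00 | 82.8 | 16.6 |

(readings scatter by 1 percentage point)

- what was read earlier has a scatter of 1 percentage point, one standard deviation

* share of target in target plus uncatalysed product at 0.40 s
* share of target in target plus uncatalysed product at 8.0 s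
* share of target in target plus uncatalysed product at 3.0 min

But the burst follows no single charge. Oak and cedar differ in both reagent and catalyst, yet their ratios of equivalents to loading are close, and their mean readings are 14.6% and 15.4%. So reagent and catalyst appear to compete for the substrate.

The flask charges half the equivalents of ash at equal loading, so the ash reading scales to 0.391 for its burst odds, uncatalysed product over the rest of the substrate charged, a branching ratio that belongs to this recipe.

Cedar, with twice the flask's loading, reads 98.0% for target plus uncatalysed product at 1.50 min, and the flask has twice that time. So the reckoning here takes the flask as finished and puts the late share at 71.9%. But 8.0 s lies earlier than any reading, so the odds give no firm early share.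

The forecast, which says of the burst “It tracks their ratio”, gives 5%, 25% and 72.5%, the last a little above the reckoning here.

The flask gives 1.67%, 25.6% and 72.4%.

    substrate + catalyst → catalyst + intermediate (k = 470 M⁻¹ s⁻¹)
    reagent + catalyst + intermediate → catalyst + target (k = 1800 M⁻² s⁻¹)
    substrate + reagent → uncatalysed product (k = 0.240 M⁻¹ s⁻¹)

At 0.300 min the flask holds 16.5% substrate, 23.2% uncatalysed product, 42.6% intermediate and 17.7% target. By 1.50 min, substrate stands at 0.0189% and uncatalysed product at 27.2%, while intermediate has fallen to 10.1% and target has risen to 62.6%.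

The neighbour flask at 0.020 M keeps the equivalents and loading, so the odds again give 28.1% uncatalysed product and a late share of 71.9% if finished. It computes to 27.6% uncatalysed product, but at 3.00 min it still holds 36.0% intermediate, and its share is 56.8%.

The readings come from a simulation for an exercise.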